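**Abbreviations:** TBS = tert-butyldimethylsilyl, TES = triethylsilyl, Bn = benzyl, TRIP = 3,3'-bis(2,4,6-triisopropylphenyl)-1,1'-binaphthyl-2,2'-diyl hydrogen phosphate, DDQ = 2,3-dichloro-5,6-dicyano-1,4-benzoquinone, NBS = N-bromosuccinimide, mCPBA = 3-chloroperbenzoic acid, DMAP = 4-(dimethylamino)pyridine. "Bottom", "middle" and "top" denote the three flavan units, read from the acylated unit upwards.

## Analysis of the target

The target is a procyanidin-type trimer: an epicatechin top unit (2R,3R, 2,3-cis), a catechin middle unit and a catechin bottom unit (both 2R,3S, 2,3-trans), joined by a 4β→8 bond (top to middle) and a 4α→8 bond (middle to bottom). The bottom O3 carries (S)-1-hydroxy-6-oxocyclohex-2-ene-1-carboxylate, a six-membered ring whose quaternary carbinol C1 is flanked by the C6 ketone, the C2=C3 alkene and the ester carbonyl. There are nine stereocentres: C2 and C3 of each flavan unit, C4 of the top and middle units, and C1 of the acyl ring. In the middle unit the C2 aryl, the C3 oxygen and the C4 aryl are all trans; in the top unit the C4 bond is trans to O3 and to the C2 aryl. Sensitive features are twelve phenols, two interflavan bonds that are cleaved by acid through C4 cations, and an α-hydroxy-β-keto ester that is degraded by base and whose alkene forbids a final hydrogenolysis. The synthesis is hard because both C4–C8 bonds need control of position (C8 against C6) and of C4 configuration, three secondary hydroxyls must be told apart so that only the bottom O3 is acylated, and the protecting groups must come off under mildly acidic, non-reducing conditions. The strategy rests on ring C of the middle unit: O1, C2 with its catechol ring, C3 with its oxygen and C4 bonded to C8 of the bottom unit map onto an aryl-substituted ortho-quinone methide (O1, C8a, C4a, C4) and an (E)-2-arylvinyl ester (C2, C3).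

## Retrosynthetic reasoning

**35 to 33.** No skeletal bond is cut. The last operation must spare the hydroxy keto ester and its alkene, so all twelve phenols and the two free secondary hydroxyls are traced back to silyl ethers, the tertiary hydroxyl to a triethylsilyl ether and the C6 ketone to a methyl enol ether. The forward step is desilylation by acidic fluoride to 34, then brief hydrolysis of the enol ether; base and hydrogen never meet the acyl group.

**33 to 24 and 31.** The ester C–O bond at the bottom O3 is cut. The acyl group is the most fragile part and is attached last, and 24 has only this one free hydroxyl. The acid is taken as the enol ether 31 and not as the keto acid, because a β-keto acid would lose carbon dioxide and a free ketone beside a quaternary carbon invites retro-Claisen cleavage. The forward reaction must join a fully substituted acid to a secondary alcohol and goes through the mixed anhydride 32.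

**31 back to 25.** The C1–O bond of the acyl ring is cut. The carbinol comes from oxygen transfer to the planar enolate 28, and the ring with both alkenes and the masked ketone comes from dearomatising reduction of 25 to 26. An allyl ester (27, 29, 30) is chosen so that the acid can be freed under neutral conditions without touching the enol ether. The forward oxygenation has to select one face of 28.

**24 to 23, then to 18 and 22.** The C4(top)–C8(middle) bond is cut. The top unit is 2,3-cis, and capture of its C4 cation trans to the C3 substituent gives the 4β bond reliably; C8 of the middle ring is the most open nucleophilic position of 18. The bromine at C8 of 22 stops the electrophile and the product from reacting further. It is removed together with the benzyl ether in the step from 23 to 24, before the alkene of the acyl group exists.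

**22 back to 19.** C4–O and C8–Br bonds and the silyl ethers are cut: benzylic oxidation at C4, bromination at C8 and exhaustive silylation of 19 via 20 and 21.

**18 to 17 to 16.** Only a protecting group is changed. The acetate left at the middle O3 could not be removed at the end beside the acyl group, so it is exchanged for a silyl ether now.

**16 to 10 and 14 (through 15).** The O1–C2 and C3–C4 bonds of ring C of the middle unit are cut. The usual cut at C4–C8 for a 2,3-trans upper unit leaves both the ring position and the C4 configuration to a cation capture. Cutting ring C instead places the C4–C8 bond in the precursor 10 and lets C2, C3 and C4 arise together. The forward reaction is dehydration of 10 to the quinone methide 15 and its [4+2] addition to the enol ester 14.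

**14 back to 11.** The enol ester C–O bond is traced to oxygen insertion into the E-enone 13, which keeps the alkene geometry; 13 comes from olefination of 12, the silyl ether of 11.

**10 to 9, then to 4 and 7 (through 8).** The bond between C8 of the bottom unit and the carbinol carbon is cut. An aryl carbanion adds to an aldehyde, which fixes the 8-position without any competition from C6. The phenol that will become O1 is carried as an allyl ether in 7 and 9 and is freed without acid.

**4 back to 1, and 7 back to 5.** Bromination at C8, benzylation of O3 and silylation of the phenols of 1 give 4 via 2 and 3. Twofold silylation of 5 to 6 and allylation of the remaining chelated phenol give 7.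

## Alternatives that were turned down

**Alternative 1:** The cut is a C–C bond of ring A of the middle unit, between the future C4a and an oxygen-bearing ring carbon. The forward key step is a base-induced Claisen cyclisation of the open-chain triketo ester A1, which closes and aromatises ring A to the chalcone A2.
- For it: the logic follows the biosynthesis, and the steps that would lead from A2 to a 2,3-trans C4 electrophile are individually known.
- Against it: it builds an aromatic ring that the chosen route takes ready-made from 5, and A1 has competing aldol and lactone cyclisation modes. A2 contains none of the nine stereocentres, both interflavan bonds are still to be made by cation coupling, and its benzyl ethers would have to be exchanged before the acyl alkene appears.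
- Comparison: on precedent of the single steps it is stronger than the chosen key step. The chosen strategy offers ring C with three stereocentres and the lower interflavan bond in one convergent step, at a far lower step count.

**Alternative 2:** The cut is inside the acyl ring, where the C6 ketone and C5 methylene are traced to an epoxide across C5–C6. The forward key step is epoxidation of the prochiral dienol ester A3 with VO(OiPr)3, a chiral bishydroxamic acid and tBuOOH, syn to the tertiary hydroxyl, giving A4 and fixing C1.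
- For it: the quaternary centre is set by a hydroxyl-directed, catalyst-controlled desymmetrisation, and the acid component has no stereocentre before esterification.
- Against it: A4 must still be isomerised to the ketone with the hydride shift going the right way, against migration of the ester or alkenyl group. A3 can aromatise by loss of water under acid, and the chiral alcohol part makes the epoxidation a matched or mismatched case. It also treats only the acyl group of a monomer and leaves the trimer core open.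
- Comparison: for C1 it is stronger than the reagent-controlled enolate oxygenation of step 21, whose facial sense is assumed. The chosen strategy offers a solution to the core, and it fixes the ketone position unambiguously through the enol ether.

**Alternative 3:** The cut is the C1–C2 bond of the acyl ring. The forward key step is a 1,2-shift in the cyclopentenyl carbinol keto ester A5 under Cu(OTf)2 chelation: the alkenyl ring carbon moves to the keto carbon, the ring grows to six members and the carbinol becomes the C6 ketone of A6. If copper holds the hydroxyl and keto oxygens syn, the (R)-carbinol should give the (S) centre.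
- For it: quaternary carbon, ketone and ring are formed in one stereospecific step directly on the alcohol, so no hindered acid has to be coupled.
- Against it: ketol shifts are reversible, and migration of the saturated ring carbon instead would put the alkene in conjugation with the ketone; only migratory aptitude decides. A6 is itself a ketol that can shift again, a Lewis acid late in the synthesis threatens the interflavan bonds, and the core is again left open.
- Comparison: on atom economy and on avoiding the hindered esterification it is stronger. The chosen strategy keeps Lewis acids away from the finished acyl group and puts its risk into the step that solves the trimer core.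

Key step: step 11

## Route

**Assumptions (remarks on the chemistry):**
- The enantiomer of the phosphoric acid that furnishes 16 is the one used, and is taken as the catalyst matched with the (2R,3S) bottom unit of 10 in step 11.
- The (+)-(2R,8aS)-oxaziridine is taken to deliver oxygen to the face of enolate 28 that gives the (S)-alcohol in step 21; if the opposite is found, its antipode is used.

Step 1
Reactants: 1 (+)-catechin
Product: 2 5,7,3',4'-tetra-O-TBS-catechin
Conditions: TBSCl (4.3 equiv), imidazole, DMF, 0 °C to rt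
Reagents that add atoms: tert-butyldimethylsilyl chloride, CC(C)(C)[Si](C)(C)Cl
Why: Silylation; the four phenols react much faster than the hindered secondary 3-hydroxyl, so the tetrasilyl ether with free O3 should result, and C2 and C3 are untouched.

Step 2
Reactants: 2 5,7,3',4'-tetra-O-TBS-catechin
Product: 3 3-O-benzyl-5,7,3',4'-tetra-O-TBS-catechin
Conditions: 2-benzyloxy-1-methylpyridinium triflate (2 equiv), MgO, PhCF3, 85 °C
Reagents that add atoms: 2-benzyloxy-1-methylpyridinium triflate, C[n+]1ccccc1OCc1ccccc1.[O-]S(=O)(=O)C(F)(F)F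
Why: Benzyl transfer from the pyridinium salt under neutral conditions; no alkoxide is formed, so aryl silyl groups cannot migrate, and the alcohol oxygen is a far better nucleophile for the benzyl cation equivalent than the silyloxy arene carbons.

Step 3
Reactants: 3 3-O-benzyl-5,7,3',4'-tetra-O-TBS-catechin
Product: 4 8-bromo-3-O-benzyl-5,7,3',4'-tetra-O-TBS-catechin
Conditions: NBS (1.0 equiv), CH2Cl2, −78 to −40 °C, dark
Reagents that add atoms: N-bromosuccinimide, O=C1CCC(=O)N1Br
Why: Electrophilic aromatic bromination; C8 lies between the ring oxygen and one silyloxy group and is more open than C6 between two silyloxy groups, and ring B is less activated.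

Step 4
Reactants: 5 2,4,6-trihydroxybenzaldehyde
Product: 6 2-hydroxy-4,6-bis(TBS-oxy)benzaldehyde
Conditions: TBSCl (2.1 equiv), imidazole, CH2Cl2–DMF, 0 °C
Reagents that add atoms: tert-butyldimethylsilyl chloride, CC(C)(C)[Si](C)(C)Cl
Why: Selective silylation; the para hydroxyl and one ortho hydroxyl react, after which the last ortho hydroxyl is held in a hydrogen bond to the aldehyde and is left.

Step 5
Reactants: 6 2-hydroxy-4,6-bis(TBS-oxy)benzaldehyde
Product: 7 2-allyloxy-4,6-bis(TBS-oxy)benzaldehyde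
Conditions: allyl alcohol, PPh3, diisopropyl azodicarboxylate, THF, 0 °C to rt
Reagents that add atoms: allyl alcohol, C=CCO
Why: Mitsunobu etherification of the phenol under neutral conditions that spare the aryl silyl ethers; allyl is chosen because zerovalent palladium removes it later without acid.

Step 6
Reactants: 4 8-bromo-3-O-benzyl-5,7,3',4'-tetra-O-TBS-catechin; 7 2-allyloxy-4,6-bis(TBS-oxy)benzaldehyde
Product: 9 8-[(2-allyloxy-4,6-bis(TBS-oxy)phenyl)(hydroxy)methyl]-3-O-benzyl-5,7,3',4'-tetra-O-TBS-catechin (carbinol epimers), via aryllithium 8 (not isolated)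
Conditions: tBuLi (2.05 equiv), THF, −78 °C, 10 min; then 7, −78 °C; AcOH in THF at −78 °C
Reagents that add atoms: none
Why: Bromine–lithium exchange and 1,2-addition of the aryllithium to the aldehyde fix the link at C8; the quench is made cold so that silyl groups do not shift to carbon or to the new alkoxide, and the carbinol configuration is irrelevant because it is lost in step 11.

Step 7
Reactants: 9 8-[(2-allyloxy-4,6-bis(TBS-oxy)phenyl)(hydroxy)methyl]-3-O-benzyl-5,7,3',4'-tetra-O-TBS-catechin
Product: 10 8-[hydroxy(2-hydroxy-4,6-bis(TBS-oxy)phenyl)methyl]-3-O-benzyl-5,7,3',4'-tetra-O-TBS-catechin (carbinol epimers)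
Conditions: Pd(PPh3)4 (5 mol %), morpholine, THF, rt; filtration through Et3N-deactivated silica
Reagents that add atoms: none
Why: Tsuji–Trost deallylation; morpholine takes the allyl group from the π-allyl complex and keeps the medium basic, so the very acid-labile benzhydrol should survive.

Step 8
Reactants: 11 3,4-dihydroxybenzaldehyde
Product: 12 3,4-bis(TBS-oxy)benzaldehyde
Conditions: TBSCl (2.3 equiv), imidazole, DMF, rt
Reagents that add atoms: tert-butyldimethylsilyl chloride, CC(C)(C)[Si](C)(C)Cl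
Why: Silylation of both phenols.

Step 9
Reactants: 12 3,4-bis(TBS-oxy)benzaldehyde
Product: 13 (E)-4-[3,4-bis(TBS-oxy)phenyl]but-3-en-2-one
Conditions: Ph3P=CHC(O)CH3, toluene, 90 °C
Reagents that add atoms: 1-(triphenylphosphoranylidene)propan-2-one, CC(=O)C=P(c1ccccc1)(c1ccccc1)c1ccccc1
Why: Wittig olefination with a stabilised ylide under neutral conditions should give the E-enone.

Step 10
Reactants: 13 (E)-4-[3,4-bis(TBS-oxy)phenyl]but-3-en-2-one
Product: 14 (E)-2-[3,4-bis(TBS-oxy)phenyl]ethenyl acetate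
Conditions: mCPBA (1.1 equiv), NaHCO3, CH2Cl2, 0 °C to rt
Reagents that add atoms: 3-chloroperbenzoic acid, OOC(=O)c1cccc(Cl)c1
Why: Baeyer–Villiger oxidation; the alkenyl group migrates in preference to methyl with retention of the alkene geometry, so the E-enol acetate is obtained without an enolisation step, and the peracid is limited to avoid epoxidising the product.

Step 11
Reactants: 10 8-[hydroxy(2-hydroxy-4,6-bis(TBS-oxy)phenyl)methyl]-3-O-benzyl-5,7,3',4'-tetra-O-TBS-catechin; 14 (E)-2-[3,4-bis(TBS-oxy)phenyl]ethenyl acetate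
Product: 16 3-O-acetyl-5,7,3',4'-tetra-O-TBS-catechin-(4α→8)-3-O-benzyl-5,7,3',4'-tetra-O-TBS-catechin, via ortho-quinone methide 15 (not isolated)
Conditions: TRIP (10 mol %, enantiomer chosen for the drawn configuration of 16), 14 (2.5 equiv), 4 Å molecular sieves, toluene, 0 °C to rt
Reagents that add atoms: none
Why: Proposed new method: the phosphoric acid protonates the benzylic hydroxyl of 10 and loss of water gives the aryl-substituted ortho-quinone methide 15, held to the chiral phosphate by a hydrogen bond at its carbonyl oxygen, after which C4 of 15 bonds to the acetoxy-bearing carbon of 14 while the benzylic carbon of 14, its developing charge carried by the para-silyloxy group, is taken up by the quinone methide oxygen; the closest known reaction type is the chiral-phosphoric-acid-catalysed [4+2] cycloaddition of ortho-quinone methides from ortho-hydroxybenzhydrols with electron-rich styrenes to cis-2,4-diarylchromans, and a β-acetoxystyrene as the 2π partner is the step beyond it. Ring C of the middle unit closes by an asynchronous inverse-electron-demand hetero-Diels–Alder addition, suprafacial on the alkene, which in its stepwise limit is C3–C4 bond formation followed by 6-exo-trig capture of the para-quinoid benzylic cation by O1. C2 and C3 end up trans because the E geometry of 14 is carried into the ring, and in the stepwise limit the same follows from closure with aryl and acetoxy equatorial, the acetoxy carbonyl shielding the cation on the side syn to the C3 oxygen. C4 ends up trans to C3 and cis to the C2 aryl if 14 approaches with its aryl group endo and its acetoxy group exo to the methide that carries the bottom unit on the outside, the mode that gives cis-2,4-diarylchromans in the known cases; this is the least secure element, because the 5-silyloxy group crowds that geometry. The absolute sense (2R) is set by the face of 15 left open in the pocket of the phosphate, with the (2R,3S) bottom unit as a second, fixed bias, so one catalyst enantiomer is matched. The step needs regioselectivity (C4 to the acetoxy carbon), which the 3,4-bis(silyloxy)phenyl group secures because benzylic stabilisation outweighs the weak donor effect of an acyloxy group; it needs a single quinone methide, which the one free phenol of 10 secures; and it needs the 4→8 link, which is already present in 10. Molecular sieves take up the water so that 14 is not hydrolysed.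

Step 12
Reactants: 16 3-O-acetyl-5,7,3',4'-tetra-O-TBS-catechin-(4α→8)-3-O-benzyl-5,7,3',4'-tetra-O-TBS-catechin
Product: 17 5,7,3',4'-tetra-O-TBS-catechin-(4α→8)-3-O-benzyl-5,7,3',4'-tetra-O-TBS-catechin
Conditions: iBu2AlH (3 equiv), CH2Cl2, −78 °C; aq. potassium sodium tartrate
Reagents that add atoms: none
Why: Reductive cleavage of the acetate; hydride attacks only the ester carbonyl, whereas basic methanolysis would strip the aryl silyl ethers.

Step 13
Reactants: 17 5,7,3',4'-tetra-O-TBS-catechin-(4α→8)-3-O-benzyl-5,7,3',4'-tetra-O-TBS-catechin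
Product: 18 3,5,7,3',4'-penta-O-TBS-catechin-(4α→8)-3-O-benzyl-5,7,3',4'-tetra-O-TBS-catechin
Conditions: TBSOTf, 2,6-lutidine, CH2Cl2, 0 °C to rt
Reagents that add atoms: tert-butyldimethylsilyl triflate, CC(C)(C)[Si](C)(C)OS(=O)(=O)C(F)(F)F
Why: Silylation of the hindered secondary hydroxyl with the silyl triflate; this blocks the middle O3 for step 24 with a group that leaves in the final fluoride step.

Step 14
Reactants: 19 (−)-epicatechin
Product: 20 3,5,7,3',4'-penta-O-TBS-epicatechin
Conditions: TBSCl (7 equiv), imidazole, DMAP (cat.), DMF, 50 °C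
Reagents that add atoms: tert-butyldimethylsilyl chloride, CC(C)(C)[Si](C)(C)Cl
Why: Exhaustive silylation of the four phenols and the axial 3-hydroxyl; the conditions are not basic enough to epimerise C2.

Step 15
Reactants: 20 3,5,7,3',4'-penta-O-TBS-epicatechin
Product: 21 8-bromo-3,5,7,3',4'-penta-O-TBS-epicatechin
Conditions: NBS (1.0 equiv), CH2Cl2, −78 to −40 °C, dark
Reagents that add atoms: N-bromosuccinimide, O=C1CCC(=O)N1Br
Why: Electrophilic bromination at C8 for the same steric reason as in step 3; the bromine later blocks this position against self-condensation.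

Step 16
Reactants: 21 8-bromo-3,5,7,3',4'-penta-O-TBS-epicatechin
Product: 22 8-bromo-4β-(2-ethoxyethoxy)-3,5,7,3',4'-penta-O-TBS-epicatechin
Conditions: DDQ (2 equiv), 2-ethoxyethanol (5 equiv), CH2Cl2, rt
Reagents that add atoms: 2-ethoxyethanol, CCOCCO
Why: Benzylic oxidation by hydride abstraction at C4, whose cation is stabilised by the 5- and 7-oxygens; the alcohol adds trans to the 3-silyloxy group, and this centre is lost again in step 17.

Step 17
Reactants: 18 3,5,7,3',4'-penta-O-TBS-catechin-(4α→8)-3-O-benzyl-5,7,3',4'-tetra-O-TBS-catechin; 22 8-bromo-4β-(2-ethoxyethoxy)-3,5,7,3',4'-penta-O-TBS-epicatechin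
Product: 23 8-bromo-3,5,7,3',4'-penta-O-TBS-epicatechin-(4β→8)-3,5,7,3',4'-penta-O-TBS-catechin-(4α→8)-3-O-benzyl-5,7,3',4'-tetra-O-TBS-catechin
Conditions: 22 (1.5 equiv), Me3SiOTf (0.5 equiv), CH2Cl2, −78 to −40 °C; Et3N
Reagents that add atoms: none
Why: Lewis-acid ionisation of the C4 ether and Friedel–Crafts capture of the flavan-4-yl cation by C8 of the middle ring, the most open nucleophilic position of 18; attack anti to the 3-silyloxy group of the 2,3-cis unit should give the 4β bond, and the bromine keeps 22 and 23 from adding further cations.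

Step 18
Reactants: 23 8-bromo-3,5,7,3',4'-penta-O-TBS-epicatechin-(4β→8)-3,5,7,3',4'-penta-O-TBS-catechin-(4α→8)-3-O-benzyl-5,7,3',4'-tetra-O-TBS-catechin
Product: 24 3,5,7,3',4'-penta-O-TBS-epicatechin-(4β→8)-3,5,7,3',4'-penta-O-TBS-catechin-(4α→8)-5,7,3',4'-tetra-O-TBS-catechin
Conditions: H2 (1 atm), Pd(OH)2 on carbon, Et3N, EtOAc–THF, rt
Reagents that add atoms: none
Why: Hydrogenolysis removes the benzyl ether and the aryl bromide in one operation while silyl ethers and interflavan bonds stay; it is placed here because no alkene is present yet.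

Step 19
Reactants: 25 2-methoxybenzoic acid
Product: 26 2-methoxycyclohexa-2,5-diene-1-carboxylic acid (racemic)
Conditions: Li, NH3(l), THF, −78 °C; NH4Cl; cold aq. NaH2PO4 (pH 5)
Reagents that add atoms: none
Why: Birch reduction; the carboxylate directs reduction to C1 and C4, leaving the enol ether and one isolated alkene, which are the masked C6 ketone and the C2=C3 alkene of the acyl ring.

Step 20
Reactants: 26 2-methoxycyclohexa-2,5-diene-1-carboxylic acid
Product: 27 allyl 2-methoxycyclohexa-2,5-diene-1-carboxylate (racemic)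
Conditions: allyl bromide, KHCO3, DMF, 0 °C to rt
Reagents that add atoms: allyl bromide, C=CCBr
Why: SN2 alkylation of the carboxylate with a base too weak to move the alkenes into conjugation; the allyl ester can later be cleaved without acid or hydroxide.

Step 21
Reactants: 27 allyl 2-methoxycyclohexa-2,5-diene-1-carboxylate
Product: 29 allyl (S)-1-hydroxy-2-methoxycyclohexa-2,5-diene-1-carboxylate, via potassium enolate 28 (not isolated)
Conditions: KN(SiMe3)2, THF, −78 °C; (+)-(2R,8aS)-(camphorsulfonyl)oxaziridine, −78 °C; aq. NH4Cl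
Reagents that add atoms: (+)-(2R,8aS)-(camphorsulfonyl)oxaziridine, CC1(C)[C@@H]2CC[C@]13CS(=O)(=O)N4O[C@@]34C2
Why: Asymmetric enolate oxidation with an enantiopure N-sulfonyloxaziridine; the planar enolate erases the racemic centre, oxygen enters at C1 as in alkylations of such dienolates, and the reagent selects the face (sense as assumed above).

Step 22
Reactants: 29 allyl (S)-1-hydroxy-2-methoxycyclohexa-2,5-diene-1-carboxylate
Product: 30 allyl (S)-2-methoxy-1-(triethylsilyloxy)cyclohexa-2,5-diene-1-carboxylate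
Conditions: TESOTf, 2,6-lutidine, CH2Cl2, −78 to 0 °C
Reagents that add atoms: triethylsilyl triflate, CC[Si](CC)(CC)OS(=O)(=O)C(F)(F)F
Why: Silylation of the tertiary hydroxyl with a silyl triflate and a hindered base; the small triethylsilyl group keeps the later esterification feasible and leaves in the final fluoride step.

Step 23
Reactants: 30 allyl (S)-2-methoxy-1-(triethylsilyloxy)cyclohexa-2,5-diene-1-carboxylate
Product: 31 (S)-2-methoxy-1-(triethylsilyloxy)cyclohexa-2,5-diene-1-carboxylic acid
Conditions: Pd(PPh3)4 (3 mol %), morpholine, THF, 0 °C to rt; cold aq. NaH2PO4 (pH 5); used at once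
Reagents that add atoms: none
Why: Tsuji–Trost deallylation frees the acid without hydroxide or strong acid, so the enol ether, the silyl ether and the quaternary centre stay intact.

Step 24
Reactants: 24 3,5,7,3',4'-penta-O-TBS-epicatechin-(4β→8)-3,5,7,3',4'-penta-O-TBS-catechin-(4α→8)-5,7,3',4'-tetra-O-TBS-catechin; 31 (S)-2-methoxy-1-(triethylsilyloxy)cyclohexa-2,5-diene-1-carboxylic acid
Product: 33 fully silylated trimer with the bottom O3 acylated by 31, via mixed anhydride 32 (not isolated)
Conditions: 31 (2 equiv), 2,4,6-trichlorobenzoyl chloride, Et3N, toluene, rt; then 24, DMAP, toluene, rt to 40 °C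
Reagents that add atoms: none
Why: Yamaguchi esterification; the mixed anhydride and DMAP activate the fully substituted acid, and the bottom O3 is the only free hydroxyl of 24.

Step 25
Reactants: 33 fully silylated trimer with the bottom O3 acylated by 31
Product: 35 epicatechin-(4β→8)-catechin-(4α→8)-catechin acylated at the bottom O3 with (S)-1-hydroxy-6-oxocyclohex-2-ene-1-carboxylic acid (the target), via desilylated enol ether 34 (not isolated)
Conditions: HF·pyridine, pyridine, THF, 0 °C to rt; then aq. HCl (pH 2), THF–H2O, 0 °C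
Reagents that add atoms: water, O
Why: Acidic fluoride cleaves all fifteen silyl ethers without base; dilute acid then protonates the enol ether at carbon and hydrolyses it to the C6 ketone, so the base-labile hydroxy keto ester is unveiled only at the very end.

## Compound list

1 | (+)-catechin, (2R,3S) | O[C@H]1Cc2c(O)cc(O)cc2O[C@@H]1c1ccc(O)c(O)c1 | starting material
2 | 5,7,3',4'-tetra-O-TBS-catechin | O[C@H]1Cc2c(O[Si](C)(C)C(C)(C)C)cc(O[Si](C)(C)C(C)(C)C)cc2O[C@@H]1c1ccc(O[Si](C)(C)C(C)(C)C)c(O[Si](C)(C)C(C)(C)C)c1 | intermediate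
3 | 3-O-benzyl-5,7,3',4'-tetra-O-TBS-catechin | c1ccccc1CO[C@H]1Cc2c(O[Si](C)(C)C(C)(C)C)cc(O[Si](C)(C)C(C)(C)C)cc2O[C@@H]1c1ccc(O[Si](C)(C)C(C)(C)C)c(O[Si](C)(C)C(C)(C)C)c1 | intermediate
4 | 8-bromo-3-O-benzyl-5,7,3',4'-tetra-O-TBS-catechin | c1ccccc1CO[C@H]1Cc2c(O[Si](C)(C)C(C)(C)C)cc(O[Si](C)(C)C(C)(C)C)c(Br)c2O[C@@H]1c1ccc(O[Si](C)(C)C(C)(C)C)c(O[Si](C)(C)C(C)(C)C)c1 | intermediate
5 | 2,4,6-trihydroxybenzaldehyde | O=Cc1c(O)cc(O)cc1O | starting material
6 | 2-hydroxy-4,6-bis(TBS-oxy)benzaldehyde | O=Cc1c(O)cc(O[Si](C)(C)C(C)(C)C)cc1O[Si](C)(C)C(C)(C)C | intermediate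
7 | 2-allyloxy-4,6-bis(TBS-oxy)benzaldehyde | O=Cc1c(OCC=C)cc(O[Si](C)(C)C(C)(C)C)cc1O[Si](C)(C)C(C)(C)C | intermediate
8 | 8-lithio-3-O-benzyl-5,7,3',4'-tetra-O-TBS-catechin (aryllithium) | c1ccccc1CO[C@H]1Cc2c(O[Si](C)(C)C(C)(C)C)cc(O[Si](C)(C)C(C)(C)C)c([Li])c2O[C@@H]1c1ccc(O[Si](C)(C)C(C)(C)C)c(O[Si](C)(C)C(C)(C)C)c1 | intermediate
9 | 8-[(2-allyloxy-4,6-bis(TBS-oxy)phenyl)(hydroxy)methyl]-3-O-benzyl-5,7,3',4'-tetra-O-TBS-catechin (carbinol epimers) | c1ccccc1CO[C@H]1Cc2c(O[Si](C)(C)C(C)(C)C)cc(O[Si](C)(C)C(C)(C)C)c(C(O)c3c(OCC=C)cc(O[Si](C)(C)C(C)(C)C)cc3O[Si](C)(C)C(C)(C)C)c2O[C@@H]1c1ccc(O[Si](C)(C)C(C)(C)C)c(O[Si](C)(C)C(C)(C)C)c1 | intermediate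
10 | 8-[hydroxy(2-hydroxy-4,6-bis(TBS-oxy)phenyl)methyl]-3-O-benzyl-5,7,3',4'-tetra-O-TBS-catechin (carbinol epimers) | c1ccccc1CO[C@H]1Cc2c(O[Si](C)(C)C(C)(C)C)cc(O[Si](C)(C)C(C)(C)C)c(C(O)c3c(O)cc(O[Si](C)(C)C(C)(C)C)cc3O[Si](C)(C)C(C)(C)C)c2O[C@@H]1c1ccc(O[Si](C)(C)C(C)(C)C)c(O[Si](C)(C)C(C)(C)C)c1 | intermediate
11 | 3,4-dihydroxybenzaldehyde | O=Cc1ccc(O)c(O)c1 | starting material
12 | 3,4-bis(TBS-oxy)benzaldehyde | O=Cc1ccc(O[Si](C)(C)C(C)(C)C)c(O[Si](C)(C)C(C)(C)C)c1 | intermediate
13 | (E)-4-[3,4-bis(TBS-oxy)phenyl]but-3-en-2-one | CC(=O)/C=C/c1ccc(O[Si](C)(C)C(C)(C)C)c(O[Si](C)(C)C(C)(C)C)c1 | intermediate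
14 | (E)-2-[3,4-bis(TBS-oxy)phenyl]ethenyl acetate | CC(=O)O/C=C/c1ccc(O[Si](C)(C)C(C)(C)C)c(O[Si](C)(C)C(C)(C)C)c1 | intermediate
15 | ortho-quinone methide from 10: 6-[(3-O-benzyl-5,7,3',4'-tetra-O-TBS-catechin-8-yl)methylidene]-3,5-bis(TBS-oxy)cyclohexa-2,4-dien-1-one (alkene geometry open) | c1ccccc1CO[C@H]1Cc2c(O[Si](C)(C)C(C)(C)C)cc(O[Si](C)(C)C(C)(C)C)c(C=C3C(=O)C=C(O[Si](C)(C)C(C)(C)C)C=C3O[Si](C)(C)C(C)(C)C)c2O[C@@H]1c1ccc(O[Si](C)(C)C(C)(C)C)c(O[Si](C)(C)C(C)(C)C)c1 | intermediate
16 | 3-O-acetyl-5,7,3',4'-tetra-O-TBS-catechin-(4α→8)-3-O-benzyl-5,7,3',4'-tetra-O-TBS-catechin | c1ccccc1CO[C@H]1Cc2c(O[Si](C)(C)C(C)(C)C)cc(O[Si](C)(C)C(C)(C)C)c([C@@H]3c4c(O[Si](C)(C)C(C)(C)C)cc(O[Si](C)(C)C(C)(C)C)cc4O[C@H](c4ccc(O[Si](C)(C)C(C)(C)C)c(O[Si](C)(C)C(C)(C)C)c4)[C@H]3OC(C)=O)c2O[C@@H]1c1ccc(O[Si](C)(C)C(C)(C)C)c(O[Si](C)(C)C(C)(C)C)c1 | intermediate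
17 | 5,7,3',4'-tetra-O-TBS-catechin-(4α→8)-3-O-benzyl-5,7,3',4'-tetra-O-TBS-catechin (middle 3-OH free) | c1ccccc1CO[C@H]1Cc2c(O[Si](C)(C)C(C)(C)C)cc(O[Si](C)(C)C(C)(C)C)c([C@@H]3c4c(O[Si](C)(C)C(C)(C)C)cc(O[Si](C)(C)C(C)(C)C)cc4O[C@H](c4ccc(O[Si](C)(C)C(C)(C)C)c(O[Si](C)(C)C(C)(C)C)c4)[C@H]3O)c2O[C@@H]1c1ccc(O[Si](C)(C)C(C)(C)C)c(O[Si](C)(C)C(C)(C)C)c1 | intermediate
18 | 3,5,7,3',4'-penta-O-TBS-catechin-(4α→8)-3-O-benzyl-5,7,3',4'-tetra-O-TBS-catechin | c1ccccc1CO[C@H]1Cc2c(O[Si](C)(C)C(C)(C)C)cc(O[Si](C)(C)C(C)(C)C)c([C@@H]3c4c(O[Si](C)(C)C(C)(C)C)cc(O[Si](C)(C)C(C)(C)C)cc4O[C@H](c4ccc(O[Si](C)(C)C(C)(C)C)c(O[Si](C)(C)C(C)(C)C)c4)[C@H]3O[Si](C)(C)C(C)(C)C)c2O[C@@H]1c1ccc(O[Si](C)(C)C(C)(C)C)c(O[Si](C)(C)C(C)(C)C)c1 | intermediate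
19 | (−)-epicatechin, (2R,3R) | O[C@@H]1Cc2c(O)cc(O)cc2O[C@@H]1c1ccc(O)c(O)c1 | starting material
20 | 3,5,7,3',4'-penta-O-TBS-epicatechin | CC(C)(C)[Si](C)(C)O[C@@H]1Cc2c(O[Si](C)(C)C(C)(C)C)cc(O[Si](C)(C)C(C)(C)C)cc2O[C@@H]1c1ccc(O[Si](C)(C)C(C)(C)C)c(O[Si](C)(C)C(C)(C)C)c1 | intermediate
21 | 8-bromo-3,5,7,3',4'-penta-O-TBS-epicatechin | CC(C)(C)[Si](C)(C)O[C@@H]1Cc2c(O[Si](C)(C)C(C)(C)C)cc(O[Si](C)(C)C(C)(C)C)c(Br)c2O[C@@H]1c1ccc(O[Si](C)(C)C(C)(C)C)c(O[Si](C)(C)C(C)(C)C)c1 | intermediate
22 | 8-bromo-4β-(2-ethoxyethoxy)-3,5,7,3',4'-penta-O-TBS-epicatechin (3,4-trans) | CCOCCO[C@H]1c2c(O[Si](C)(C)C(C)(C)C)cc(O[Si](C)(C)C(C)(C)C)c(Br)c2O[C@H](c2ccc(O[Si](C)(C)C(C)(C)C)c(O[Si](C)(C)C(C)(C)C)c2)[C@@H]1O[Si](C)(C)C(C)(C)C | intermediate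
23 | 8-bromo-3,5,7,3',4'-penta-O-TBS-epicatechin-(4β→8)-3,5,7,3',4'-penta-O-TBS-catechin-(4α→8)-3-O-benzyl-5,7,3',4'-tetra-O-TBS-catechin | c1ccccc1CO[C@H]1Cc2c(O[Si](C)(C)C(C)(C)C)cc(O[Si](C)(C)C(C)(C)C)c([C@@H]3c4c(O[Si](C)(C)C(C)(C)C)cc(O[Si](C)(C)C(C)(C)C)c([C@H]5c6c(O[Si](C)(C)C(C)(C)C)cc(O[Si](C)(C)C(C)(C)C)c(Br)c6O[C@H](c6ccc(O[Si](C)(C)C(C)(C)C)c(O[Si](C)(C)C(C)(C)C)c6)[C@@H]5O[Si](C)(C)C(C)(C)C)c4O[C@H](c4ccc(O[Si](C)(C)C(C)(C)C)c(O[Si](C)(C)C(C)(C)C)c4)[C@H]3O[Si](C)(C)C(C)(C)C)c2O[C@@H]1c1ccc(O[Si](C)(C)C(C)(C)C)c(O[Si](C)(C)C(C)(C)C)c1 | intermediate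
24 | 3,5,7,3',4'-penta-O-TBS-epicatechin-(4β→8)-3,5,7,3',4'-penta-O-TBS-catechin-(4α→8)-5,7,3',4'-tetra-O-TBS-catechin (bottom 3-OH free) | O[C@H]1Cc2c(O[Si](C)(C)C(C)(C)C)cc(O[Si](C)(C)C(C)(C)C)c([C@@H]3c4c(O[Si](C)(C)C(C)(C)C)cc(O[Si](C)(C)C(C)(C)C)c([C@H]5c6c(O[Si](C)(C)C(C)(C)C)cc(O[Si](C)(C)C(C)(C)C)cc6O[C@H](c6ccc(O[Si](C)(C)C(C)(C)C)c(O[Si](C)(C)C(C)(C)C)c6)[C@@H]5O[Si](C)(C)C(C)(C)C)c4O[C@H](c4ccc(O[Si](C)(C)C(C)(C)C)c(O[Si](C)(C)C(C)(C)C)c4)[C@H]3O[Si](C)(C)C(C)(C)C)c2O[C@@H]1c1ccc(O[Si](C)(C)C(C)(C)C)c(O[Si](C)(C)C(C)(C)C)c1 | intermediate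
25 | 2-methoxybenzoic acid | COc1ccccc1C(=O)O | starting material
26 | 2-methoxycyclohexa-2,5-diene-1-carboxylic acid (racemic) | COC1=CCC=CC1C(=O)O | intermediate
27 | allyl 2-methoxycyclohexa-2,5-diene-1-carboxylate (racemic) | COC1=CCC=CC1C(=O)OCC=C | intermediate
28 | potassium enolate of 27 | COC1=CCC=CC1=C([O-])OCC=C.[K+] | intermediate
29 | allyl (S)-1-hydroxy-2-methoxycyclohexa-2,5-diene-1-carboxylate | COC1=CCC=C[C@@]1(O)C(=O)OCC=C | intermediate
30 | allyl (S)-2-methoxy-1-(triethylsilyloxy)cyclohexa-2,5-diene-1-carboxylate | COC1=CCC=C[C@@]1(O[Si](CC)(CC)CC)C(=O)OCC=C | intermediate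
31 | (S)-2-methoxy-1-(triethylsilyloxy)cyclohexa-2,5-diene-1-carboxylic acid | COC1=CCC=C[C@@]1(O[Si](CC)(CC)CC)C(=O)O | intermediate
32 | mixed anhydride of 31 with 2,4,6-trichlorobenzoic acid | COC1=CCC=C[C@@]1(O[Si](CC)(CC)CC)C(=O)OC(=O)c1c(Cl)cc(Cl)cc1Cl | intermediate
33 | 3,5,7,3',4'-penta-O-TBS-epicatechin-(4β→8)-3,5,7,3',4'-penta-O-TBS-catechin-(4α→8)-5,7,3',4'-tetra-O-TBS-catechin, bottom 3-O-[(S)-2-methoxy-1-(triethylsilyloxy)cyclohexa-2,5-diene-1-carboxylate] | COC1=CCC=C[C@@]1(O[Si](CC)(CC)CC)C(=O)O[C@H]1Cc2c(O[Si](C)(C)C(C)(C)C)cc(O[Si](C)(C)C(C)(C)C)c([C@@H]3c4c(O[Si](C)(C)C(C)(C)C)cc(O[Si](C)(C)C(C)(C)C)c([C@H]5c6c(O[Si](C)(C)C(C)(C)C)cc(O[Si](C)(C)C(C)(C)C)cc6O[C@H](c6ccc(O[Si](C)(C)C(C)(C)C)c(O[Si](C)(C)C(C)(C)C)c6)[C@@H]5O[Si](C)(C)C(C)(C)C)c4O[C@H](c4ccc(O[Si](C)(C)C(C)(C)C)c(O[Si](C)(C)C(C)(C)C)c4)[C@H]3O[Si](C)(C)C(C)(C)C)c2O[C@@H]1c1ccc(O[Si](C)(C)C(C)(C)C)c(O[Si](C)(C)C(C)(C)C)c1 | intermediate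
34 | epicatechin-(4β→8)-catechin-(4α→8)-catechin, bottom 3-O-[(S)-1-hydroxy-2-methoxycyclohexa-2,5-diene-1-carboxylate] | COC1=CCC=C[C@@]1(O)C(=O)O[C@H]1Cc2c(O)cc(O)c([C@@H]3c4c(O)cc(O)c([C@H]5c6c(O)cc(O)cc6O[C@H](c6ccc(O)c(O)c6)[C@@H]5O)c4O[C@H](c4ccc(O)c(O)c4)[C@H]3O)c2O[C@@H]1c1ccc(O)c(O)c1 | intermediate
35 | epicatechin-(4β→8)-catechin-(4α→8)-catechin, bottom 3-O-[(S)-1-hydroxy-6-oxocyclohex-2-ene-1-carboxylate] (CNP0159807.2) | O=C1CCC=C[C@@]1(O)C(=O)O[C@H]1Cc2c(O)cc(O)c([C@@H]3c4c(O)cc(O)c([C@H]5c6c(O)cc(O)cc6O[C@H](c6ccc(O)c(O)c6)[C@@H]5O)c4O[C@H](c4ccc(O)c(O)c4)[C@H]3O)c2O[C@@H]1c1ccc(O)c(O)c1 | target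

## Step count and least certain steps

Total step count: 25. Longest linear sequence: 12 steps (steps 1, 2, 3, 6, 7, 11, 12, 13, 17, 18, 24, 25).

**Step 11 (key step, new method).** The quinone methide 15 is strongly stabilised and shielded on both sides of the methide carbon, so addition of the only moderately nucleophilic enol ester may be slower than self-condensation through a free aromatic position of a second molecule of 10. The approach may also be poorly face-selective or may go acetoxy-endo, giving the 3,4-cis arrangement, and the catalyst may be mismatched with the bottom unit. Fallback by known flavan-4-yl cation chemistry, setting out from 2 and 3 and coming back at 16: 2 is acetylated (Ac2O, DMAP, pyridine) to 3-O-acetyl-5,7,3',4'-tetra-O-TBS-catechin F1. DDQ and 2-ethoxyethanol in CH2Cl2 oxidise C4 to 3-O-acetyl-4-(2-ethoxyethoxy)-5,7,3',4'-tetra-O-TBS-catechin F2. F2 is ionised with Me3SiOTf in CH2Cl2 at −78 °C in the presence of an excess of 3, whose C8 captures the cation anti to the participating 3-acetoxy group to give 16.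

**Step 6.** In the aryllithium 8 a silyl group may shift from O7 to the carbanion carbon, or from an aryl oxygen to the new alkoxide before the quench, and addition between two doubly ortho-substituted partners may be slow enough to let this happen. Fallback from 3, coming back at 9: iodination of 3 with N-iodosuccinimide gives 8-iodo-3-O-benzyl-5,7,3',4'-tetra-O-TBS-catechin F3. Iodine–magnesium exchange with iPrMgCl·LiCl in THF gives the arylmagnesium chloride F4, a carbanion that does not trigger silyl shifts. F4 adds to 7 at 0 °C to give 9.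

**Step 17.** Four ortho silyloxy groups crowd the new bond, so capture of the cation may become slower than ionisation of the existing interflavan bond of 18 by the Lewis acid (scrambling) or than attack through C6. Fallback from 22, coming back at 23: 22 is converted with benzyl mercaptan and BF3·OEt2 at −78 °C into 4β-benzylthio-8-bromo-3,5,7,3',4'-penta-O-TBS-epicatechin F5. F5 is activated toward 18 with the thiophilic salt AgBF4 in THF at 0 °C, without Brønsted or hard Lewis acid, to give 23.

**Step 21.** The oxaziridine may discriminate poorly between the faces of 28, or in the wrong sense. Fallback from 27, coming back at 31: 27 is hydroxylated without stereocontrol (KN(SiMe3)2, then racemic 2-(phenylsulfonyl)-3-phenyloxaziridine) to the racemic hydroxy ester F6. Deallylation (Pd(PPh3)4, morpholine) gives the racemic hydroxy acid F7. Crystallisation with 1-phenylethylamine, used as whichever enantiomer gives the less soluble salt of the (S)-acid, gives the salt F8. Treatment of F8 with excess TESOTf and 2,6-lutidine gives the bis-silyl compound F9, whose silyl ester is hydrolysed on work-up with aq. NaH2PO4 to give 31.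

**Step 24.** Acyl transfer from the crowded anhydride 32 may be slower than attack at the trichlorobenzoyl carbonyl, so that 24 is capped with the wrong acyl group. Fallback from 24 and 26, coming back at 34 within step 25: 24 is esterified with the less hindered acid 26 (dicyclohexylcarbodiimide, DMAP) to the dienyl ester F10 (C1 epimers). Its potassium enolate (KN(SiMe3)2, −78 °C) is oxygenated with the oxaziridine of step 21 to the tertiary alcohol F11, the two faces now being told apart by reagent and substrate together. F11 is desilylated under the conditions of step 25 to 34.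

**Step 25.** Cleavage of the two hindered secondary silyl ethers may be incomplete, and the free polyphenol may suffer acid cleavage of its interflavan bonds during the enol ether hydrolysis. Fallback from 33, coming back at 35: the order is reversed. Aqueous oxalic acid in THF hydrolyses the enol ether and the tertiary silyl ether while the phenols are still silylated and the interflavan bonds are at their most robust, giving the silylated hydroxy ketone F12. Et3N·3HF in THF then removes the fourteen TBS groups close to neutrality to give 35.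

## Further compounds

F1 | step 11 | 3-O-acetyl-5,7,3',4'-tetra-O-TBS-catechin | CC(=O)O[C@H]1Cc2c(O[Si](C)(C)C(C)(C)C)cc(O[Si](C)(C)C(C)(C)C)cc2O[C@@H]1c1ccc(O[Si](C)(C)C(C)(C)C)c(O[Si](C)(C)C(C)(C)C)c1
F2 | step 11 | 3-O-acetyl-4-(2-ethoxyethoxy)-5,7,3',4'-tetra-O-TBS-catechin (C4 epimers, centre lost on ionisation) | CC(=O)O[C@H]1C(OCCOCC)c2c(O[Si](C)(C)C(C)(C)C)cc(O[Si](C)(C)C(C)(C)C)cc2O[C@@H]1c1ccc(O[Si](C)(C)C(C)(C)C)c(O[Si](C)(C)C(C)(C)C)c1
F3 | step 6 | 8-iodo-3-O-benzyl-5,7,3',4'-tetra-O-TBS-catechin | c1ccccc1CO[C@H]1Cc2c(O[Si](C)(C)C(C)(C)C)cc(O[Si](C)(C)C(C)(C)C)c(I)c2O[C@@H]1c1ccc(O[Si](C)(C)C(C)(C)C)c(O[Si](C)(C)C(C)(C)C)c1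
F4 | step 6 | 8-(chloromagnesio)-3-O-benzyl-5,7,3',4'-tetra-O-TBS-catechin | c1ccccc1CO[C@H]1Cc2c(O[Si](C)(C)C(C)(C)C)cc(O[Si](C)(C)C(C)(C)C)c([Mg]Cl)c2O[C@@H]1c1ccc(O[Si](C)(C)C(C)(C)C)c(O[Si](C)(C)C(C)(C)C)c1
F5 | step 17 | 4β-benzylthio-8-bromo-3,5,7,3',4'-penta-O-TBS-epicatechin | c1ccccc1CS[C@H]1c2c(O[Si](C)(C)C(C)(C)C)cc(O[Si](C)(C)C(C)(C)C)c(Br)c2O[C@H](c2ccc(O[Si](C)(C)C(C)(C)C)c(O[Si](C)(C)C(C)(C)C)c2)[C@@H]1O[Si](C)(C)C(C)(C)C
F6 | step 21 | racemic allyl 1-hydroxy-2-methoxycyclohexa-2,5-diene-1-carboxylate | COC1=CCC=CC1(O)C(=O)OCC=C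
F7 | step 21 | racemic 1-hydroxy-2-methoxycyclohexa-2,5-diene-1-carboxylic acid | COC1=CCC=CC1(O)C(=O)O
F8 | step 21 | 1-phenylethylammonium (S)-1-hydroxy-2-methoxycyclohexa-2,5-diene-1-carboxylate (hand of the amine not drawn) | COC1=CCC=C[C@@]1(O)C(=O)[O-].CC(c1ccccc1)[NH3+]
F9 | step 21 | triethylsilyl (S)-2-methoxy-1-(triethylsilyloxy)cyclohexa-2,5-diene-1-carboxylate | COC1=CCC=C[C@@]1(O[Si](CC)(CC)CC)C(=O)O[Si](CC)(CC)CC
F10 | step 24 | 24 acylated at the bottom O3 with 2-methoxycyclohexa-2,5-diene-1-carboxylic acid (C1 epimers) | COC1=CCC=CC1C(=O)O[C@H]1Cc2c(O[Si](C)(C)C(C)(C)C)cc(O[Si](C)(C)C(C)(C)C)c([C@@H]3c4c(O[Si](C)(C)C(C)(C)C)cc(O[Si](C)(C)C(C)(C)C)c([C@H]5c6c(O[Si](C)(C)C(C)(C)C)cc(O[Si](C)(C)C(C)(C)C)cc6O[C@H](c6ccc(O[Si](C)(C)C(C)(C)C)c(O[Si](C)(C)C(C)(C)C)c6)[C@@H]5O[Si](C)(C)C(C)(C)C)c4O[C@H](c4ccc(O[Si](C)(C)C(C)(C)C)c(O[Si](C)(C)C(C)(C)C)c4)[C@H]3O[Si](C)(C)C(C)(C)C)c2O[C@@H]1c1ccc(O[Si](C)(C)C(C)(C)C)c(O[Si](C)(C)C(C)(C)C)c1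
F11 | step 24 | 24 acylated at the bottom O3 with (S)-1-hydroxy-2-methoxycyclohexa-2,5-diene-1-carboxylic acid | COC1=CCC=C[C@@]1(O)C(=O)O[C@H]1Cc2c(O[Si](C)(C)C(C)(C)C)cc(O[Si](C)(C)C(C)(C)C)c([C@@H]3c4c(O[Si](C)(C)C(C)(C)C)cc(O[Si](C)(C)C(C)(C)C)c([C@H]5c6c(O[Si](C)(C)C(C)(C)C)cc(O[Si](C)(C)C(C)(C)C)cc6O[C@H](c6ccc(O[Si](C)(C)C(C)(C)C)c(O[Si](C)(C)C(C)(C)C)c6)[C@@H]5O[Si](C)(C)C(C)(C)C)c4O[C@H](c4ccc(O[Si](C)(C)C(C)(C)C)c(O[Si](C)(C)C(C)(C)C)c4)[C@H]3O[Si](C)(C)C(C)(C)C)c2O[C@@H]1c1ccc(O[Si](C)(C)C(C)(C)C)c(O[Si](C)(C)C(C)(C)C)c1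
F12 | step 25 | 24 acylated at the bottom O3 with (S)-1-hydroxy-6-oxocyclohex-2-ene-1-carboxylic acid (fourteen TBS ethers retained) | O=C1CCC=C[C@@]1(O)C(=O)O[C@H]1Cc2c(O[Si](C)(C)C(C)(C)C)cc(O[Si](C)(C)C(C)(C)C)c([C@@H]3c4c(O[Si](C)(C)C(C)(C)C)cc(O[Si](C)(C)C(C)(C)C)c([C@H]5c6c(O[Si](C)(C)C(C)(C)C)cc(O[Si](C)(C)C(C)(C)C)cc6O[C@H](c6ccc(O[Si](C)(C)C(C)(C)C)c(O[Si](C)(C)C(C)(C)C)c6)[C@@H]5O[Si](C)(C)C(C)(C)C)c4O[C@H](c4ccc(O[Si](C)(C)C(C)(C)C)c(O[Si](C)(C)C(C)(C)C)c4)[C@H]3O[Si](C)(C)C(C)(C)C)c2O[C@@H]1c1ccc(O[Si](C)(C)C(C)(C)C)c(O[Si](C)(C)C(C)(C)C)c1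
A1 | alternative 1 | ethyl (E)-9-[3,4-bis(benzyloxy)phenyl]-3,5,7-trioxonon-8-enoate | CCOC(=O)CC(=O)CC(=O)CC(=O)/C=C/c1ccc(OCc2ccccc2)c(OCc2ccccc2)c1
A2 | alternative 1 | (E)-3,4-bis(benzyloxy)-2',4',6'-trihydroxychalcone | O=C(/C=C/c1ccc(OCc2ccccc2)c(OCc2ccccc2)c1)c1c(O)cc(O)cc1O
A3 | alternative 2 | 5,7,3',4'-tetra-O-TBS-catechin 3-O-(1-hydroxycyclohexa-2,5-diene-1-carboxylate) | OC1(C=CCC=C1)C(=O)O[C@H]1Cc2c(O[Si](C)(C)C(C)(C)C)cc(O[Si](C)(C)C(C)(C)C)cc2O[C@@H]1c1ccc(O[Si](C)(C)C(C)(C)C)c(O[Si](C)(C)C(C)(C)C)c1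
A4 | alternative 2 | 5,7,3',4'-tetra-O-TBS-catechin 3-O-(syn-2-hydroxy-7-oxabicyclo[4.1.0]hept-3-ene-2-carboxylate) | [C@@H]12O[C@@H]1CC=C[C@@]2(O)C(=O)O[C@H]1Cc2c(O[Si](C)(C)C(C)(C)C)cc(O[Si](C)(C)C(C)(C)C)cc2O[C@@H]1c1ccc(O[Si](C)(C)C(C)(C)C)c(O[Si](C)(C)C(C)(C)C)c1
A5 | alternative 3 | 5,7,3',4'-tetra-O-TBS-catechin 3-O-[2-((R)-1-hydroxycyclopent-2-en-1-yl)-2-oxoacetate] | O=C(C(=O)O[C@H]1Cc2c(O[Si](C)(C)C(C)(C)C)cc(O[Si](C)(C)C(C)(C)C)cc2O[C@@H]1c1ccc(O[Si](C)(C)C(C)(C)C)c(O[Si](C)(C)C(C)(C)C)c1)[C@]1(O)C=CCC1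
A6 | alternative 3 | 5,7,3',4'-tetra-O-TBS-catechin 3-O-[(S)-1-hydroxy-6-oxocyclohex-2-ene-1-carboxylate] | O=C1CCC=C[C@@]1(O)C(=O)O[C@H]1Cc2c(O[Si](C)(C)C(C)(C)C)cc(O[Si](C)(C)C(C)(C)C)cc2O[C@@H]1c1ccc(O[Si](C)(C)C(C)(C)C)c(O[Si](C)(C)C(C)(C)C)c1
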